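**Plan**
1. Retrosynthetic cuts, in order: the C-1–C-2 bond of each cyclopentanol (two-fold retro carbonyl-ene, leaving an α-branched aldehyde with a 4-methylpent-3-enyl chain); then, in each oxane ring (O-1, C-2 to C-6), the O-1–C-6 and C-2–C-3 bonds, after raising C-6 to a lactone carbonyl; last the two exocyclic C-5=CH bonds (to succinaldehyde).
2. Enabling feature: in each oxane ring the O–CH2 carbon C-6 and the C-4–C-3 ethano arm are both attached to the alkylidene carbon C-5. With C-6 as an ester, C-3–C-4–C-5(=CH)–C-6 is a (Z)-2-alkylidene-4-metallobutanoate: C-3 adds to an aldehyde carbon (the future C-2) and the ester C-6 captures the new alkoxide O-1. The twofold axis through the central CH2–CH2 bond lets both rings form in one operation.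
3. Forward order: the C12 diene-diester chain is joined first (two-fold Z-selective olefination of succinaldehyde); both oxane rings arise together as 3-alkylidene δ-lactones in the key step; the lactone carbonyls are reduced to CH2; both cyclopentane rings are closed last.
4. Stereochemistry: the side-chain centre comes from oxazolidinone-controlled hydroxymethylation; oxane C-2 from a chiral titanium bis-sulfonamide catalyst in the alkylzinc addition; both Z alkenes from the Still–Gennari step; cyclopentanol C-1 and C-2 by relay from the α-centre in the ene closure.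

Key step: step 11

Remark: each two-directional step is written as one two-fold reaction at the two identical ends of the twofold-symmetric compound.

**Step 1**
Reactants: 1 6-methylhept-5-enoic acid; 2 (4R)-4-benzyl-1,3-oxazolidin-2-one
Product: 4 (4R)-4-benzyl-3-(6-methylhept-5-enoyl)-1,3-oxazolidin-2-one, via mixed pivalic anhydride 3 (not isolated)
Conditions: t-BuCOCl, Et3N, THF, −20 °C; then LiCl, 2, −20 → 20 °C
Reagents that add atoms: none
Why: N-acylation of the oxazolidinone by a mixed anhydride (mixed-anhydride acylation) is a standard imide synthesis and touches no stereocentre.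

**Step 2**
Reactants: 4 (4R)-4-benzyl-3-(6-methylhept-5-enoyl)-1,3-oxazolidin-2-one
Product: 6 (4R)-4-benzyl-3-[(2S)-2-(hydroxymethyl)-6-methylhept-5-enoyl]-1,3-oxazolidin-2-one, via chlorotitanium enolate 5 (not isolated)
Conditions: TiCl4, i-Pr2NEt, CH2Cl2, 0 °C; then 1,3,5-trioxane, TiCl4, 0 °C
Reagents that add atoms: 1,3,5-trioxane, C1OCOCO1
Why: Auxiliary-controlled aldol-type hydroxymethylation: the chelated (Z)-titanium enolate should take up formaldehyde on the face opposite the benzyl group, which sets the α-centre as S.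

**Step 3**
Reactants: 6 (4R)-4-benzyl-3-[(2S)-2-(hydroxymethyl)-6-methylhept-5-enoyl]-1,3-oxazolidin-2-one
Product: 7 (4R)-4-benzyl-3-[(2S)-2-({[tert-butyl(diphenyl)silyl]oxy}methyl)-6-methylhept-5-enoyl]-1,3-oxazolidin-2-one
Conditions: t-BuPh2SiCl, imidazole, DMF, 20 °C
Reagents that add atoms: tert-butyl(chloro)diphenylsilane, CC(C)(C)[Si](Cl)(c1ccccc1)c1ccccc1
Why: Silyl ether formation at the primary alcohol gives a robust, non-chelating protecting group that is slow to migrate.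

**Step 4**
Reactants: 7 (4R)-4-benzyl-3-[(2S)-2-({[tert-butyl(diphenyl)silyl]oxy}methyl)-6-methylhept-5-enoyl]-1,3-oxazolidin-2-one
Product: 8 (2R)-2-({[tert-butyl(diphenyl)silyl]oxy}methyl)-6-methylhept-5-en-1-ol
Conditions: LiBH4, MeOH (1 equiv), Et2O, 0 °C
Reagents that add atoms: none
Why: Reductive cleavage of the N-acyl oxazolidinone by hydride reduction should release the primary alcohol without enolising the α-centre (the descriptor changes only through the priority rules).

**Step 5**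
Reactants: 8 (2R)-2-({[tert-butyl(diphenyl)silyl]oxy}methyl)-6-methylhept-5-en-1-ol
Product: 9 (2S)-2-({[tert-butyl(diphenyl)silyl]oxy}methyl)-6-methylhept-5-enal
Conditions: TEMPO (cat.), PhI(OAc)2, CH2Cl2, 20 °C; used at once
Reagents that add atoms: none
Why: Oxoammonium (TEMPO) oxidation of the primary alcohol works without base, so the α-stereocentre of the aldehyde should be kept.

**Step 6**
Reactants: 10 methyl 2-[bis(2,2,2-trifluoroethoxy)phosphoryl]acetate; 11 tert-butyl(2-iodoethoxy)dimethylsilane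
Product: 13 methyl 2-[bis(2,2,2-trifluoroethoxy)phosphoryl]-4-{[tert-butyl(dimethyl)silyl]oxy}butanoate (racemic), via sodium phosphonoacetate enolate 12 (not isolated)
Conditions: NaH, DMSO, 20 °C; then 11, 20 → 50 °C
Reagents that add atoms: none
Why: SN2 C-alkylation of the stabilised phosphonoacetate anion by a primary iodide installs the future C-4–C-3 arm in protected form.

**Step 7**
Reactants: 14 2,5-dimethoxytetrahydrofuran (cis/trans mixture)
Product: 15 succinaldehyde (butanedial)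
Conditions: H2O, 90 °C; extraction into CH2Cl2; used at once
Reagents that add atoms: water, O
Why: Hydrolysis of the cyclic bis-acetal frees the dialdehyde that supplies the central CH2–CH2 bridge.

**Step 8**
Reactants: 13 methyl 2-[bis(2,2,2-trifluoroethoxy)phosphoryl]-4-{[tert-butyl(dimethyl)silyl]oxy}butanoate (2.2 equiv); 15 succinaldehyde
Product: 17 dimethyl (2Z,6Z)-2,7-bis(2-{[tert-butyl(dimethyl)silyl]oxy}ethyl)octa-2,6-dienedioate, via potassium phosphonate anion 16 (not isolated)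
Conditions: KN(SiMe3)2, 18-crown-6, THF, −78 °C; then 15, −78 °C
Reagents that add atoms: none
Why: Two-fold Still–Gennari olefination: the trifluoroethyl phosphonate adducts collapse under kinetic control to the Z-trisubstituted enoates, which places each ester carbon (future C-6) cis to the bridge.

**Step 9**
Reactants: 17 dimethyl (2Z,6Z)-2,7-bis(2-{[tert-butyl(dimethyl)silyl]oxy}ethyl)octa-2,6-dienedioate
Product: 18 dimethyl (2Z,6Z)-2,7-bis(2-bromoethyl)octa-2,6-dienedioate
Conditions: Ph3PBr2, CH2Cl2, 0 → 20 °C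
Reagents that add atoms: triphenylphosphine dibromide, BrP(Br)(c1ccccc1)(c1ccccc1)c1ccccc1
Why: Appel-type direct conversion of the silyl ethers into bromides via alkoxyphosphonium ions avoids the free γ-hydroxy esters, which would close to butyrolactones.

**Step 10**
Reactants: 18 dimethyl (2Z,6Z)-2,7-bis(2-bromoethyl)octa-2,6-dienedioate
Product: 19 dimethyl (2Z,6Z)-2,7-bis(2-iodoethyl)octa-2,6-dienedioate
Conditions: NaI, acetone, reflux, dark
Reagents that add atoms: sodium iodide, [Na+].[I-]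
Why: Finkelstein halide exchange gives the primary iodides needed for mild zinc insertion.

**Step 11**
Reactants: 19 dimethyl (2Z,6Z)-2,7-bis(2-iodoethyl)octa-2,6-dienedioate; 9 (2S)-2-({[tert-butyl(diphenyl)silyl]oxy}methyl)-6-methylhept-5-enal (2.4 equiv)
Product: 23 (3Z,3'Z,6R,6'R)-3,3'-(butane-1,4-diylidene)bis[6-((2S)-1-{[tert-butyl(diphenyl)silyl]oxy}-6-methylhept-5-en-2-yl)oxan-2-one], via bis(iodozinc) reagent 20 (not isolated), via mixed bis(alkylzinc) reagent 21 (not isolated), via bis(zinc alkoxide) 22 (not isolated)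
Conditions: Zn dust (activated by BrCH2CH2Br, Me3SiCl), THF, 40 °C; Me3SiCH2Li, −78 °C; solvent exchanged for Et2O; 9, Ti(OiPr)4, (1S,2S)-N,N'-cyclohexane-1,2-diylbis(trifluoromethanesulfonamide) (16 mol %), −20 → 20 °C; 1 M HCl work-up
Reagents that add atoms: none
Why: Zinc inserts into both primary C–I bonds, Me3SiCH2Li converts each end into a mixed diorganozinc whose Me3SiCH2 group does not transfer, and the chiral titanium bis-sulfonamide complex then delivers each C-3 carbon to the Re face of aldehyde 9 (new C-2–C-3 bond), after which each alkoxide O-1 attacks the geminal ester carbon C-6 and expels methoxide (new O-1–C-6 bond). The closest known reaction type is the titanium-catalysed enantioselective addition of functionalised alkyl(trimethylsilylmethyl)zinc reagents to aldehydes, joined to the lactonisation of δ-hydroxy esters. Each oxanone ring closes by 6-exo-trig acyl substitution, which is easy because the ester and the hydroxyalkyl arm sit on the same trigonal carbon C-5. The new stereocentre C-2 of each ring is set by the (1S,2S)-ligand (reagent control), which has to override only a weak opposing bias of the α-centre of 9 because both of its carbon substituents are CH2 groups. The step needs chemoselectivity for the aldehyde over the enoate esters, secured by the inertness of alkylzinc reagents toward esters, and retention of both Z double bonds, secured because neither alkene takes part. Complete two-fold reaction is favoured by the slight excess of 9.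

**Step 12**
Reactants: 23 (3Z,3'Z,6R,6'R)-3,3'-(butane-1,4-diylidene)bis[6-((2S)-1-{[tert-butyl(diphenyl)silyl]oxy}-6-methylhept-5-en-2-yl)oxan-2-one]
Product: 24 (3Z,3'Z,6R,6'R)-3,3'-(butane-1,4-diylidene)bis[6-((2S)-1-{[tert-butyl(diphenyl)silyl]oxy}-6-methylhept-5-en-2-yl)oxan-2-ol] (C-2 epimers)
Conditions: i-Bu2AlH, CH2Cl2, −78 °C; aq. potassium sodium tartrate
Reagents that add atoms: none
Why: Half-reduction of the lactones by 1,2-hydride addition should stop at the lactols because the aluminium hemiacetals are stable at low temperature.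

**Step 13**
Reactants: 24 bis-lactol (C-2 epimers)
Product: 25 (2R,2'R,5Z,5'Z)-5,5'-(butane-1,4-diylidene)bis[2-((2S)-1-{[tert-butyl(diphenyl)silyl]oxy}-6-methylhept-5-en-2-yl)oxane]
Conditions: Et3SiH, BF3·OEt2, CH2Cl2, −78 °C
Reagents that add atoms: none
Why: Reductive deoxygenation of the lactols (ionic hydrogenation): each oxocarbenium ion should take hydride at its own carbon C-6, which removes the helper carbonyl and leaves the exocyclic Z alkene in place.

**Step 14**
Reactants: 25 bis-oxane bis-silyl ether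
Product: 26 (2S,2'S)-diol: 5,5'-(butane-1,4-diylidene)bis-oxane (2R,2'R,5Z,5'Z) carrying at each C-2 a (2S)-1-hydroxy-6-methylhept-5-en-2-yl group
Conditions: Bu4NF, THF, 20 °C
Reagents that add atoms: none
Why: Fluoride-induced desilylation frees both primary alcohols and leaves the allylic ethers and alkenes untouched.

**Step 15**
Reactants: 26 diol
Product: 27 (2R,2'R)-dialdehyde: 5,5'-(butane-1,4-diylidene)bis-oxane (2R,2'R,5Z,5'Z) carrying at each C-2 a (2R)-6-methyl-1-oxohept-5-en-2-yl group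
Conditions: TEMPO (cat.), PhI(OAc)2, CH2Cl2, 20 °C; used crude
Reagents that add atoms: none
Why: Oxoammonium (TEMPO) oxidation without base should give the dialdehyde without epimerising the α-centres or opening the β-alkoxy aldehyde (the descriptor changes only through the priority rules).

**Step 16**
Reactants: 27 dialdehyde
Product: 28 testudinariol A, (1S,1'S,2R,2'R,5S,5'S)-5,5'-[(2R,2'R,5Z,5'Z)-5,5'-(butane-1,4-diylidene)bis(oxane-2-yl)]bis[2-(prop-1-en-2-yl)cyclopentan-1-ol]
Conditions: Me2AlCl (2.2 equiv), CH2Cl2, −78 → −40 °C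
Reagents that add atoms: none
Why: Two-fold Lewis-acid-promoted intramolecular carbonyl-ene reaction: the closed transition state, in which an allylic methyl hydrogen passes to the complexed oxygen, should place OH and isopropenyl cis and keep the α-oxanyl substituent anti to the oxygen, which sets C-1 and C-2 of each cyclopentanol from the existing α-centre.

**Compound list**
1 | 6-methylhept-5-enoic acid | CC(C)=CCCCC(=O)O | starting material
2 | (4R)-4-benzyl-1,3-oxazolidin-2-one | O=C1OC[C@@H](Cc2ccccc2)N1 | starting material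
3 | 6-methylhept-5-enoic pivalic anhydride | CC(C)=CCCCC(=O)OC(=O)C(C)(C)C | intermediate
4 | (4R)-4-benzyl-3-(6-methylhept-5-enoyl)-1,3-oxazolidin-2-one | CC(C)=CCCCC(=O)N1C(=O)OC[C@H]1Cc1ccccc1 | intermediate
5 | trichlorotitanium (Z)-enolate of 4 | CC(C)=CCC/C=C(\O[Ti](Cl)(Cl)Cl)N1C(=O)OC[C@H]1Cc1ccccc1 | intermediate
6 | (4R)-4-benzyl-3-[(2S)-2-(hydroxymethyl)-6-methylhept-5-enoyl]-1,3-oxazolidin-2-one | CC(C)=CCC[C@@H](CO)C(=O)N1C(=O)OC[C@H]1Cc1ccccc1 | intermediate
7 | (4R)-4-benzyl-3-[(2S)-2-({[tert-butyl(diphenyl)silyl]oxy}methyl)-6-methylhept-5-enoyl]-1,3-oxazolidin-2-one | CC(C)=CCC[C@@H](CO[Si](c1ccccc1)(c1ccccc1)C(C)(C)C)C(=O)N1C(=O)OC[C@H]1Cc1ccccc1 | intermediate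
8 | (2R)-2-({[tert-butyl(diphenyl)silyl]oxy}methyl)-6-methylhept-5-en-1-ol | CC(C)=CCC[C@@H](CO[Si](c1ccccc1)(c1ccccc1)C(C)(C)C)CO | intermediate
9 | (2S)-2-({[tert-butyl(diphenyl)silyl]oxy}methyl)-6-methylhept-5-enal | CC(C)=CCC[C@@H](CO[Si](c1ccccc1)(c1ccccc1)C(C)(C)C)C=O | intermediate
10 | methyl 2-[bis(2,2,2-trifluoroethoxy)phosphoryl]acetate | COC(=O)CP(=O)(OCC(F)(F)F)OCC(F)(F)F | starting material
11 | tert-butyl(2-iodoethoxy)dimethylsilane | CC(C)(C)[Si](C)(C)OCCI | starting material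
12 | sodium salt of 10 (phosphonoacetate enolate) | COC(=O)[CH-]P(=O)(OCC(F)(F)F)OCC(F)(F)F.[Na+] | intermediate
13 | methyl 2-[bis(2,2,2-trifluoroethoxy)phosphoryl]-4-{[tert-butyl(dimethyl)silyl]oxy}butanoate (racemic) | COC(=O)C(CCO[Si](C)(C)C(C)(C)C)P(=O)(OCC(F)(F)F)OCC(F)(F)F | intermediate
14 | 2,5-dimethoxytetrahydrofuran (cis/trans mixture) | COC1CCC(OC)O1 | starting material
15 | succinaldehyde (butanedial) | O=CCCC=O | intermediate
16 | potassium salt of 13 (phosphonate anion) | COC(=O)[C-](CCO[Si](C)(C)C(C)(C)C)P(=O)(OCC(F)(F)F)OCC(F)(F)F.[K+] | intermediate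
17 | dimethyl (2Z,6Z)-2,7-bis(2-{[tert-butyl(dimethyl)silyl]oxy}ethyl)octa-2,6-dienedioate | COC(=O)/C(CCO[Si](C)(C)C(C)(C)C)=C\CC/C=C(/CCO[Si](C)(C)C(C)(C)C)C(=O)OC | intermediate
18 | dimethyl (2Z,6Z)-2,7-bis(2-bromoethyl)octa-2,6-dienedioate | COC(=O)/C(CCBr)=C\CC/C=C(/CCBr)C(=O)OC | intermediate
19 | dimethyl (2Z,6Z)-2,7-bis(2-iodoethyl)octa-2,6-dienedioate | COC(=O)/C(CCI)=C\CC/C=C(/CCI)C(=O)OC | intermediate
20 | bis(iodozinc) reagent from 19 | COC(=O)/C(CC[Zn]I)=C\CC/C=C(/CC[Zn]I)C(=O)OC | intermediate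
21 | bis[(trimethylsilylmethyl)zinc] reagent from 20 | COC(=O)/C(CC[Zn]C[Si](C)(C)C)=C\CC/C=C(/CC[Zn]C[Si](C)(C)C)C(=O)OC | intermediate
22 | bis[(trimethylsilylmethyl)zinc] alkoxide of dimethyl (2Z,6Z)-2,7-bis[(3R,4S)-4-({[tert-butyl(diphenyl)silyl]oxy}methyl)-3-hydroxy-8-methylnon-7-en-1-yl]octa-2,6-dienedioate | CC(C)=CCC[C@@H](CO[Si](c1ccccc1)(c1ccccc1)C(C)(C)C)[C@H](O[Zn]C[Si](C)(C)C)CC/C(C(=O)OC)=C/CC/C=C(/CC[C@@H](O[Zn]C[Si](C)(C)C)[C@@H](CCC=C(C)C)CO[Si](c2ccccc2)(c2ccccc2)C(C)(C)C)C(=O)OC | intermediate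
23 | (3Z,3'Z,6R,6'R)-3,3'-(butane-1,4-diylidene)bis[6-((2S)-1-{[tert-butyl(diphenyl)silyl]oxy}-6-methylhept-5-en-2-yl)oxan-2-one] | CC(C)=CCC[C@@H](CO[Si](c1ccccc1)(c1ccccc1)C(C)(C)C)[C@H]2CC/C(=C/CC/C=C3/CC[C@H]([C@@H](CCC=C(C)C)CO[Si](c4ccccc4)(c4ccccc4)C(C)(C)C)OC3=O)C(=O)O2 | intermediate
24 | bis-lactol of 23: (3Z,3'Z,6R,6'R)-3,3'-(butane-1,4-diylidene)bis[6-((2S)-1-{[tert-butyl(diphenyl)silyl]oxy}-6-methylhept-5-en-2-yl)oxan-2-ol], C-2 epimers | CC(C)=CCC[C@@H](CO[Si](c1ccccc1)(c1ccccc1)C(C)(C)C)[C@H]2CC/C(=C/CC/C=C3/CC[C@H]([C@@H](CCC=C(C)C)CO[Si](c4ccccc4)(c4ccccc4)C(C)(C)C)OC3O)C(O)O2 | intermediate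
25 | (2R,2'R,5Z,5'Z)-5,5'-(butane-1,4-diylidene)bis[2-((2S)-1-{[tert-butyl(diphenyl)silyl]oxy}-6-methylhept-5-en-2-yl)oxane] | CC(C)=CCC[C@@H](CO[Si](c1ccccc1)(c1ccccc1)C(C)(C)C)[C@H]2CC/C(=C/CC/C=C3/CC[C@H]([C@@H](CCC=C(C)C)CO[Si](c4ccccc4)(c4ccccc4)C(C)(C)C)OC3)CO2 | intermediate
26 | diol: 5,5'-(butane-1,4-diylidene)bis-oxane (2R,2'R,5Z,5'Z) with a (2S)-1-hydroxy-6-methylhept-5-en-2-yl group at each C-2 | CC(C)=CCC[C@@H](CO)[C@H]2CC/C(=C/CC/C=C3/CC[C@H]([C@@H](CCC=C(C)C)CO)OC3)CO2 | intermediate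
27 | dialdehyde: 5,5'-(butane-1,4-diylidene)bis-oxane (2R,2'R,5Z,5'Z) with a (2R)-6-methyl-1-oxohept-5-en-2-yl group at each C-2 | CC(C)=CCC[C@@H](C=O)[C@H]2CC/C(=C/CC/C=C3/CC[C@H]([C@@H](CCC=C(C)C)C=O)OC3)CO2 | intermediate
28 | testudinariol A | C=C(C)[C@H]1CC[C@H]([C@H]2CC/C(=C/CC/C=C3/CC[C@H]([C@H]4CC[C@H](C(=C)C)[C@@H]4O)OC3)CO2)[C@H]1O | target

**Step count**
Total step count: 16. Longest linear sequence: 11 steps (steps 1–5 and 11–16).

**Steps most likely to fail**

Step 11. The two-fold alkyl transfer may stop at the mono-adduct, the catalyst may fail to override the weak opposing bias of the α-centre, and the zinc alkoxides may lactonise slowly. The fallback sets out from 7 and 19 and comes back at 23; it makes the C-2–C-3 bond by acyl transfer and the carbinol centre by ketone reduction. Imide 7 is cleaved with LiSEt (from EtSH and n-BuLi, THF, 0 °C) to the thioester S-ethyl (2S)-2-({[tert-butyl(diphenyl)silyl]oxy}methyl)-6-methylhept-5-enethioate F1. The bis(iodozinc) reagent 20, made from 19 as in step 11, is joined to F1 by Fukuyama coupling (PdCl2(PPh3)2 cat., toluene–THF, 20 °C) to give the bis(δ-keto ester) dimethyl (2Z,6Z)-2,7-bis[(4S)-4-({[tert-butyl(diphenyl)silyl]oxy}methyl)-8-methyl-3-oxonon-7-en-1-yl]octa-2,6-dienedioate F2. Corey–Bakshi–Shibata reduction (catecholborane, (S)-2-methyl-CBS-oxazaborolidine, toluene, −78 °C), in which the Felkin preference of the α-centre and the catalyst should reinforce each other, gives the bis(δ-hydroxy ester) dimethyl (2Z,6Z)-2,7-bis[(3R,4S)-4-({[tert-butyl(diphenyl)silyl]oxy}methyl)-3-hydroxy-8-methylnon-7-en-1-yl]octa-2,6-dienedioate F3. Catalytic camphorsulfonic acid (CH2Cl2, 20 °C) then closes both lactones to 23.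

Step 16. Chelation of the aluminium Lewis acid between each aldehyde and the basic ring ether oxygen β to it may lower the facial selectivity of the two ene closures, and the acid may attack the allylic ethers. The fallback sets out from 23 and comes back at 28; it closes the carbocycles on the bis-lactone, where the β-oxygen is an ester oxygen, and removes the lactone carbonyls last. Bu4NF buffered with AcOH (THF, 20 °C) gives the diol (3Z,3'Z,6R,6'R)-3,3'-(butane-1,4-diylidene)bis{6-[(2S)-1-hydroxy-6-methylhept-5-en-2-yl]oxan-2-one} F4. TEMPO and PhI(OAc)2 give the dialdehyde (3Z,3'Z,6R,6'R)-3,3'-(butane-1,4-diylidene)bis{6-[(2R)-6-methyl-1-oxohept-5-en-2-yl]oxan-2-one} F5. Me2AlCl (CH2Cl2, −78 °C) closes both rings to the bis(cyclopentanol) (3Z,3'Z,6R,6'R)-3,3'-(butane-1,4-diylidene)bis{6-[(1S,2S,3R)-2-hydroxy-3-(prop-1-en-2-yl)cyclopentyl]oxan-2-one} F6. Excess i-Bu2AlH (CH2Cl2, −78 °C) gives the corresponding bis-lactol (oxan-2-ol, C-2 epimers) F7, and Et3SiH with BF3·OEt2 (−78 °C) reduces F7 to 28.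

Step 13. Ionisation of each lactol gives a 2-alkylidene oxocarbenium ion whose charge is shared with the exocyclic carbon; rotation about the exocyclic bond, or hydride delivery to the exocyclic carbon, would erode the Z geometry or move the double bond into the ring. The fallback sets out from 23 and comes back at 25; it avoids any cation by closing the ether with a Williamson displacement. Excess i-Bu2AlH (CH2Cl2, −78 → 0 °C) reduces 23 to the tetraol (2Z,6Z)-2,7-bis[(3R,4S)-4-({[tert-butyl(diphenyl)silyl]oxy}methyl)-3-hydroxy-8-methylnon-7-en-1-yl]octa-2,6-diene-1,8-diol F8. Selective sulfonylation of the two primary allylic hydroxyls (TsCl, Et3N, Me3N·HCl cat., CH2Cl2, 0 °C) gives the corresponding 1,8-bis(4-methylbenzenesulfonate) F9, used crude. KOt-Bu (THF, 0 °C) then closes both oxane rings by 6-exo-tet displacement to give 25 with the Z alkenes untouched.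

**Further compounds**
F1 | step 11 | S-ethyl (2S)-2-({[tert-butyl(diphenyl)silyl]oxy}methyl)-6-methylhept-5-enethioate | CC(C)=CCC[C@@H](CO[Si](c1ccccc1)(c1ccccc1)C(C)(C)C)C(=O)SCC
F2 | step 11 | dimethyl (2Z,6Z)-2,7-bis[(4S)-4-({[tert-butyl(diphenyl)silyl]oxy}methyl)-8-methyl-3-oxonon-7-en-1-yl]octa-2,6-dienedioate | CC(C)=CCC[C@@H](CO[Si](c1ccccc1)(c1ccccc1)C(C)(C)C)C(=O)CC/C(C(=O)OC)=C/CC/C=C(/CCC(=O)[C@@H](CCC=C(C)C)CO[Si](c2ccccc2)(c2ccccc2)C(C)(C)C)C(=O)OC
F3 | step 11 | dimethyl (2Z,6Z)-2,7-bis[(3R,4S)-4-({[tert-butyl(diphenyl)silyl]oxy}methyl)-3-hydroxy-8-methylnon-7-en-1-yl]octa-2,6-dienedioate | CC(C)=CCC[C@@H](CO[Si](c1ccccc1)(c1ccccc1)C(C)(C)C)[C@H](O)CC/C(C(=O)OC)=C/CC/C=C(/CC[C@@H](O)[C@@H](CCC=C(C)C)CO[Si](c2ccccc2)(c2ccccc2)C(C)(C)C)C(=O)OC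
F4 | step 16 | (3Z,3'Z,6R,6'R)-3,3'-(butane-1,4-diylidene)bis{6-[(2S)-1-hydroxy-6-methylhept-5-en-2-yl]oxan-2-one} | CC(C)=CCC[C@@H](CO)[C@H]2CC/C(=C/CC/C=C3/CC[C@H]([C@@H](CCC=C(C)C)CO)OC3=O)C(=O)O2
F5 | step 16 | (3Z,3'Z,6R,6'R)-3,3'-(butane-1,4-diylidene)bis{6-[(2R)-6-methyl-1-oxohept-5-en-2-yl]oxan-2-one} | CC(C)=CCC[C@@H](C=O)[C@H]2CC/C(=C/CC/C=C3/CC[C@H]([C@@H](CCC=C(C)C)C=O)OC3=O)C(=O)O2
F6 | step 16 | (3Z,3'Z,6R,6'R)-3,3'-(butane-1,4-diylidene)bis{6-[(1S,2S,3R)-2-hydroxy-3-(prop-1-en-2-yl)cyclopentyl]oxan-2-one} | C=C(C)[C@H]1CC[C@H]([C@H]2CC/C(=C/CC/C=C3/CC[C@H]([C@H]4CC[C@H](C(=C)C)[C@@H]4O)OC3=O)C(=O)O2)[C@H]1O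
F7 | step 16 | bis-lactol of F6 (oxan-2-ol, C-2 epimers) | C=C(C)[C@H]1CC[C@H]([C@H]2CC/C(=C/CC/C=C3/CC[C@H]([C@H]4CC[C@H](C(=C)C)[C@@H]4O)OC3O)C(O)O2)[C@H]1O
F8 | step 13 | (2Z,6Z)-2,7-bis[(3R,4S)-4-({[tert-butyl(diphenyl)silyl]oxy}methyl)-3-hydroxy-8-methylnon-7-en-1-yl]octa-2,6-diene-1,8-diol | CC(C)=CCC[C@@H](CO[Si](c1ccccc1)(c1ccccc1)C(C)(C)C)[C@H](O)CC/C(CO)=C/CC/C=C(/CC[C@@H](O)[C@@H](CCC=C(C)C)CO[Si](c2ccccc2)(c2ccccc2)C(C)(C)C)CO
F9 | step 13 | 1,8-bis(4-methylbenzenesulfonate) of F8 | CC(C)=CCC[C@@H](CO[Si](c1ccccc1)(c1ccccc1)C(C)(C)C)[C@H](O)CC/C(COS(=O)(=O)c1ccc(C)cc1)=C/CC/C=C(/CC[C@@H](O)[C@@H](CCC=C(C)C)CO[Si](c2ccccc2)(c2ccccc2)C(C)(C)C)COS(=O)(=O)c2ccc(C)cc2
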